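## Retrosynthetic overview

1. Target ⇐ acetylation of an α-ketol ⇐ enolate hydroxylation of the ring A ketone ⇐ oxidation of a ring A carbinol; aryl ether ⇐ Mitsunobu coupling of isofraxidin with the primary alcohol on ring B.
2. Exocyclic methylene ⇐ Lombardo methylenation of a ring B ketone; CH2OH arm ⇐ formaldehyde aldol on the silyl enol ether from a cis-selective Me2CuLi addition to a bicyclic enone (sets the angular methyl, then the neighbouring CH).
3. Bicyclic enone ⇐ Birch reduction and hydrolysis of a 6-methoxy-1,1-dimethyltetralin-2-ol; the ring-fusion C–H is relayed thermodynamically from the carbinol centre.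
4. Carbinol ⇐ ketoreductase reduction of 6-methoxy-1,1-dimethyl-2-tetralone ⇐ gem-dimethylation of 6-methoxy-2-tetralone.
5. Ring order: both carbocycles arrive with the tetralone (ring A as such, ring B by dearomatising the anisole ring); the coumarin is bought as isofraxidin and attached late.

Assumption: the SMILES is read literally as a cis-fused decalin (ring-fusion H, angular methyl and aryloxymethyl arm on one face, acetate on the other); 6-methoxy-2-tetralone and isofraxidin are purchased.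

## Route

Step 1
Reactants: 1 6-methoxy-3,4-dihydronaphthalen-2(1H)-one (6-methoxy-2-tetralone)
Product: 3 6-methoxy-1,1-dimethyl-3,4-dihydronaphthalen-2(1H)-one, via 1-methyl ketone 2 (not isolated)
Conditions: NaH (2.2 equiv), MeI (2.5 equiv), THF, 0 → 23 °C
Reagents that add atoms: iodomethane (CI)
Why: The benzylic CH2 between arene and carbonyl is the most acidic site, so two successive enolate C-methylations (SN2 alkylation) stop at the 1,1-dimethyl ketone.

Step 2
Reactants: 3 6-methoxy-1,1-dimethyl-3,4-dihydronaphthalen-2(1H)-one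
Product: 4 (2R)-6-methoxy-1,1-dimethyl-1,2,3,4-tetrahydronaphthalen-2-ol
Conditions: (R)-selective ketoreductase (NADPH-dependent alcohol dehydrogenase), NADP+ (cat.), i-PrOH, KH2PO4/K2HPO4 buffer pH 7–DMSO, 30 °C
Reagents that add atoms: none
Why: Enzymatic asymmetric ketone reduction delivers hydride from NADPH to one enantiotopic face of the prochiral ketone (small CH2 flank versus large quaternary flank), creating the first stereocentre (2R) under catalyst control.

Step 3
Reactants: 4 (2R)-6-methoxy-1,1-dimethyl-1,2,3,4-tetrahydronaphthalen-2-ol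
Product: 5 (2R)-6-methoxy-1,1-dimethyl-1,2,3,4,5,8-hexahydronaphthalen-2-ol
Conditions: Li, NH3 (l), t-BuOH, THF, −78 → −33 °C; NH4Cl
Reagents that add atoms: none
Why: Birch reduction of the anisole ring gives the 2,5-dihydroanisole (enol ether plus tetrasubstituted ring-fusion alkene) and leaves the homobenzylic carbinol centre untouched.

Step 4
Reactants: 5 (2R)-6-methoxy-1,1-dimethyl-1,2,3,4,5,8-hexahydronaphthalen-2-ol
Product: 7 (4aS,6R)-6-hydroxy-5,5-dimethyl-4,4a,5,6,7,8-hexahydronaphthalen-2(3H)-one, via hydroxy β,γ-enone 6 (not isolated)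
Conditions: HCl (1 M aq), THF–MeOH, 23 → 40 °C; minor ring-fusion epimer separated and recycled under the same conditions
Reagents that add atoms: water (O)
Why: Enol ether hydrolysis and β,γ → α,β enone isomerisation run under thermodynamic control, and because the planar enone locks the carbinol ring in the chair with the new ring-fusion hydrogen axial, the epimer with the hydroxyl equatorial (4aS from 6R, about 4:1 expected) is favoured.

Step 5
Reactants: 7 (4aS,6R)-6-hydroxy-5,5-dimethyl-4,4a,5,6,7,8-hexahydronaphthalen-2(3H)-one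
Product: 8 (4aS,6R)-5,5-dimethyl-6-[(triethylsilyl)oxy]-4,4a,5,6,7,8-hexahydronaphthalen-2(3H)-one
Conditions: TESCl, imidazole, DMAP (cat.), DMF, 23 °C
Reagents that add atoms: chlorotriethylsilane (CC[Si](Cl)(CC)CC)
Why: Silyl ether formation masks the only acidic proton before the organocopper step and touches no stereocentre.

Step 6
Reactants: 8 (4aS,6R)-5,5-dimethyl-6-[(triethylsilyl)oxy]-4,4a,5,6,7,8-hexahydronaphthalen-2(3H)-one
Product: 9 trimethyl{[(4aS,6R,8aS)-5,5,8a-trimethyl-6-[(triethylsilyl)oxy]-3,4,4a,5,6,7,8,8a-octahydronaphthalen-2-yl]oxy}silane (cis-fused: H-4a and 8a-CH3 on the same face)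
Conditions: Me2CuLi (from CuBr·SMe2 and MeLi), TMSCl, THF, −78 → −40 °C; Et3N
Reagents that add atoms: lithium dimethylcuprate ([Li+].C[Cu-]C); chlorotrimethylsilane (C[Si](C)(C)Cl)
Why: Chlorosilane-accelerated Gilman conjugate addition delivers methyl axially to the enone ring on the face of the ring-fusion hydrogen, because the other face is 1,3-diaxial to the axial methyl of the gem-dimethyl group, giving the cis-fused angular methyl (8aS) and a regiodefined silyl enol ether.

Step 7
Reactants: 9 trimethyl{[(4aS,6R,8aS)-5,5,8a-trimethyl-6-[(triethylsilyl)oxy]-3,4,4a,5,6,7,8,8a-octahydronaphthalen-2-yl]oxy}silane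
Product: 10 (1S,4aS,6R,8aS)-1-(hydroxymethyl)-5,5,8a-trimethyl-6-[(triethylsilyl)oxy]octahydronaphthalen-2(1H)-one (CH2OH cis to 8a-CH3)
Conditions: HCHO (37% aq), Yb(OTf)3 (10 mol %), THF, 23 °C
Reagents that add atoms: formaldehyde (C=O)
Why: Lewis-acid-catalysed Mukaiyama aldol hydroxymethylation adds the small electrophile axially, anti to the axial ring bond at the adjacent quaternary carbon and therefore cis to the angular methyl (1S).

Step 8
Reactants: 10 (1S,4aS,6R,8aS)-1-(hydroxymethyl)-5,5,8a-trimethyl-6-[(triethylsilyl)oxy]octahydronaphthalen-2(1H)-one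
Product: 11 (1S,4aS,6R,8aS)-1-({[tert-butyl(dimethyl)silyl]oxy}methyl)-5,5,8a-trimethyl-6-[(triethylsilyl)oxy]octahydronaphthalen-2(1H)-one
Conditions: TBSCl, imidazole, CH2Cl2, 0 → 23 °C
Reagents that add atoms: tert-butyl(chloro)dimethylsilane (CC(C)(C)[Si](C)(C)Cl)
Why: Silylation of the primary alcohol protects the β-hydroxy ketone against retro-aldol cleavage and dehydration under conditions too mild to epimerise the α-centre.

Step 9
Reactants: 11 (1S,4aS,6R,8aS)-1-({[tert-butyl(dimethyl)silyl]oxy}methyl)-5,5,8a-trimethyl-6-[(triethylsilyl)oxy]octahydronaphthalen-2(1H)-one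
Product: 12 tert-butyl(dimethyl){[(1S,4aS,6R,8aS)-5,5,8a-trimethyl-2-methylidene-6-[(triethylsilyl)oxy]decahydronaphthalen-1-yl]methoxy}silane
Conditions: Zn, CH2Br2, TiCl4, THF–CH2Cl2, 0 → 23 °C
Reagents that add atoms: dibromomethane (BrCBr)
Why: Takai–Lombardo methylenation with the non-basic zinc/titanium methylene reagent converts the enolisable α-branched ketone into the exocyclic alkene without epimerising the adjacent centre or eliminating the β-silyloxy group.

Step 10
Reactants: 12 tert-butyl(dimethyl){[(1S,4aS,6R,8aS)-5,5,8a-trimethyl-2-methylidene-6-[(triethylsilyl)oxy]decahydronaphthalen-1-yl]methoxy}silane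
Product: 13 (2R,4aS,5S,8aS)-5-(hydroxymethyl)-1,1,4a-trimethyl-6-methylidenedecahydronaphthalen-2-ol
Conditions: Bu4NF, THF, 23 → 45 °C
Reagents that add atoms: none
Why: Fluoride-induced desilylation frees both alcohols without affecting the alkene or any stereocentre.

Step 11
Reactants: 13 (2R,4aS,5S,8aS)-5-(hydroxymethyl)-1,1,4a-trimethyl-6-methylidenedecahydronaphthalen-2-ol; 14 7-hydroxy-6,8-dimethoxy-2H-chromen-2-one (isofraxidin)
Product: 15 7-{[(1S,4aS,6R,8aS)-6-hydroxy-5,5,8a-trimethyl-2-methylidenedecahydronaphthalen-1-yl]methoxy}-6,8-dimethoxy-2H-chromen-2-one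
Conditions: PPh3, DIAD, toluene, 0 → 50 °C
Reagents that add atoms: none
Why: In this Mitsunobu etherification only the primary alcohol forms a reactive alkoxyphosphonium ion, which the acidic phenol displaces by SN2 at CH2, while the neopentyl-type secondary alcohol stays untouched and no stereocentre is involved.

Step 12
Reactants: 15 7-{[(1S,4aS,6R,8aS)-6-hydroxy-5,5,8a-trimethyl-2-methylidenedecahydronaphthalen-1-yl]methoxy}-6,8-dimethoxy-2H-chromen-2-one
Product: 16 6,8-dimethoxy-7-{[(1S,4aS,8aS)-5,5,8a-trimethyl-2-methylidene-6-oxodecahydronaphthalen-1-yl]methoxy}-2H-chromen-2-one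
Conditions: Dess–Martin periodinane, pyridine, CH2Cl2, 23 °C
Reagents that add atoms: none
Why: Dess–Martin oxidation under buffered neutral conditions gives the ketone and erases the relay carbinol centre, with coumarin and exocyclic alkene inert.

Step 13
Reactants: 16 6,8-dimethoxy-7-{[(1S,4aS,8aS)-5,5,8a-trimethyl-2-methylidene-6-oxodecahydronaphthalen-1-yl]methoxy}-2H-chromen-2-one
Product: 18 7-{[(1S,4aS,7R,8aS)-7-hydroxy-5,5,8a-trimethyl-2-methylidene-6-oxodecahydronaphthalen-1-yl]methoxy}-6,8-dimethoxy-2H-chromen-2-one, via potassium enolate 17 (not isolated)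
Conditions: KN(SiMe3)2, THF, −78 °C; racemic 2-(phenylsulfonyl)-3-phenyloxaziridine, −78 °C; NH4Cl (aq)
Reagents that add atoms: 2-(phenylsulfonyl)-3-phenyloxaziridine (O=S(=O)(c1ccccc1)N1OC1c1ccccc1)
Why: In this Davis enolate hydroxylation the ketone can enolise only towards its CH2 side, and oxygen is transferred to the face opposite the two syn-axial methyl groups (angular methyl and one gem-dimethyl), giving the equatorial hydroxyl (7R), which is also the thermodynamic epimer.

Step 14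
Reactants: 18 7-{[(1S,4aS,7R,8aS)-7-hydroxy-5,5,8a-trimethyl-2-methylidene-6-oxodecahydronaphthalen-1-yl]methoxy}-6,8-dimethoxy-2H-chromen-2-one
Product: 19 (2R,4aS,8S,8aS)-8-{[(6,8-dimethoxy-2-oxo-2H-chromen-7-yl)oxy]methyl}-4,4,8a-trimethyl-7-methylidene-3-oxodecahydronaphthalen-2-yl acetate (target)
Conditions: Ac2O, pyridine, DMAP (cat.), CH2Cl2, 0 → 23 °C
Reagents that add atoms: acetic anhydride (CC(=O)OC(C)=O)
Why: DMAP-catalysed O-acylation of the α-ketol gives the acetate with retention at the carbinol carbon, completing the target.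

## Compound list

1 | 6-methoxy-3,4-dihydronaphthalen-2(1H)-one | COc1ccc2c(c1)CCC(=O)C2 | starting material
2 | 6-methoxy-1-methyl-3,4-dihydronaphthalen-2(1H)-one (racemic, not isolated) | COc1ccc2c(c1)CCC(=O)C2C | intermediate
3 | 6-methoxy-1,1-dimethyl-3,4-dihydronaphthalen-2(1H)-one | COc1ccc2c(c1)CCC(=O)C2(C)C | intermediate
4 | (2R)-6-methoxy-1,1-dimethyl-1,2,3,4-tetrahydronaphthalen-2-ol | COc1ccc2c(c1)CC[C@@H](O)C2(C)C | intermediate
5 | (2R)-6-methoxy-1,1-dimethyl-1,2,3,4,5,8-hexahydronaphthalen-2-ol | COC1=CCC2=C(C1)CC[C@@H](O)C2(C)C | intermediate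
6 | (6R)-6-hydroxy-5,5-dimethyl-3,4,5,6,7,8-hexahydronaphthalen-2(1H)-one (not isolated) | O=C1CCC2=C(C1)CC[C@@H](O)C2(C)C | intermediate
7 | (4aS,6R)-6-hydroxy-5,5-dimethyl-4,4a,5,6,7,8-hexahydronaphthalen-2(3H)-one | O=C1CC[C@@H]2C(C)(C)[C@H](O)CCC2=C1 | intermediate
8 | (4aS,6R)-5,5-dimethyl-6-[(triethylsilyl)oxy]-4,4a,5,6,7,8-hexahydronaphthalen-2(3H)-one | O=C1CC[C@@H]2C(C)(C)[C@H](O[Si](CC)(CC)CC)CCC2=C1 | intermediate
9 | trimethyl{[(4aS,6R,8aS)-5,5,8a-trimethyl-6-[(triethylsilyl)oxy]-3,4,4a,5,6,7,8,8a-octahydronaphthalen-2-yl]oxy}silane | C[Si](C)(C)OC=1CC[C@@H]2C(C)(C)[C@H](O[Si](CC)(CC)CC)CC[C@]2(C)C=1 | intermediate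
10 | (1S,4aS,6R,8aS)-1-(hydroxymethyl)-5,5,8a-trimethyl-6-[(triethylsilyl)oxy]octahydronaphthalen-2(1H)-one | O=C1CC[C@@H]2C(C)(C)[C@H](O[Si](CC)(CC)CC)CC[C@]2(C)[C@H]1CO | intermediate
11 | (1S,4aS,6R,8aS)-1-({[tert-butyl(dimethyl)silyl]oxy}methyl)-5,5,8a-trimethyl-6-[(triethylsilyl)oxy]octahydronaphthalen-2(1H)-one | O=C1CC[C@@H]2C(C)(C)[C@H](O[Si](CC)(CC)CC)CC[C@]2(C)[C@H]1CO[Si](C)(C)C(C)(C)C | intermediate
12 | tert-butyl(dimethyl){[(1S,4aS,6R,8aS)-5,5,8a-trimethyl-2-methylidene-6-[(triethylsilyl)oxy]decahydronaphthalen-1-yl]methoxy}silane | C=C1CC[C@@H]2C(C)(C)[C@H](O[Si](CC)(CC)CC)CC[C@]2(C)[C@H]1CO[Si](C)(C)C(C)(C)C | intermediate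
13 | (2R,4aS,5S,8aS)-5-(hydroxymethyl)-1,1,4a-trimethyl-6-methylidenedecahydronaphthalen-2-ol | C=C1CC[C@@H]2C(C)(C)[C@H](O)CC[C@]2(C)[C@H]1CO | intermediate
14 | 7-hydroxy-6,8-dimethoxy-2H-chromen-2-one (isofraxidin) | COc1cc2ccc(=O)oc2c(OC)c1O | starting material
15 | 7-{[(1S,4aS,6R,8aS)-6-hydroxy-5,5,8a-trimethyl-2-methylidenedecahydronaphthalen-1-yl]methoxy}-6,8-dimethoxy-2H-chromen-2-one | C=C1CC[C@@H]2C(C)(C)[C@H](O)CC[C@]2(C)[C@H]1COc1c(OC)cc2ccc(=O)oc2c1OC | intermediate
16 | 6,8-dimethoxy-7-{[(1S,4aS,8aS)-5,5,8a-trimethyl-2-methylidene-6-oxodecahydronaphthalen-1-yl]methoxy}-2H-chromen-2-one | C=C1CC[C@@H]2C(C)(C)C(=O)CC[C@]2(C)[C@H]1COc1c(OC)cc2ccc(=O)oc2c1OC | intermediate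
17 | potassium (4aS,5S,8aS)-5-{[(6,8-dimethoxy-2-oxo-2H-chromen-7-yl)oxy]methyl}-1,1,4a-trimethyl-6-methylidene-1,4,4a,5,6,7,8,8a-octahydronaphthalen-2-olate (not isolated) | C=C1CC[C@@H]2C(C)(C)C([O-])=CC[C@]2(C)[C@H]1COc1c(OC)cc2ccc(=O)oc2c1OC.[K+] | intermediate
18 | 7-{[(1S,4aS,7R,8aS)-7-hydroxy-5,5,8a-trimethyl-2-methylidene-6-oxodecahydronaphthalen-1-yl]methoxy}-6,8-dimethoxy-2H-chromen-2-one | C=C1CC[C@@H]2C(C)(C)C(=O)[C@H](O)C[C@]2(C)[C@H]1COc1c(OC)cc2ccc(=O)oc2c1OC | intermediate
19 | (2R,4aS,8S,8aS)-8-{[(6,8-dimethoxy-2-oxo-2H-chromen-7-yl)oxy]methyl}-4,4,8a-trimethyl-7-methylidene-3-oxodecahydronaphthalen-2-yl acetate | C=C1CC[C@@H]2C(C)(C)C(=O)[C@H](OC(C)=O)C[C@]2(C)[C@H]1COc1c(OC)cc2ccc(=O)oc2c1OC | target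

## Step count and fallbacks

Total step count: 14. Longest linear sequence: 14 steps (1 → 19); isofraxidin 14 enters at step 11.

The three steps most likely to fail:

Step 4. The ring-fusion hydrogen is only relayed thermodynamically from the carbinol centre, so the bias is modest. The fallback sets out from 3 and comes back at 7. Ketalisation of 3 (ethylene glycol, TsOH, benzene, reflux) gives the ethylene ketal F1, and Birch reduction (Li, NH3, t-BuOH) gives the dihydroanisole ketal F2. Oxalic acid in aqueous MeOH hydrolyses only the enol ether, giving the achiral β,γ-enone ketal F3. A 9-amino-9-deoxy-epi-cinchona primary amine with a carboxylic acid cocatalyst (iminium–base catalysis, enantioselective 1,3-proton shift) then sets the ring-fusion centre directly, giving the (4aS)-enone ketal F4. PPTS in wet acetone releases the (4aS)-enedione F5, and the same ketoreductase reduces its saturated ketone to 7. The minor enantiomer of F5 ends up as the separable ring-fusion epimer.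

Step 6. Conjugate methylation at a congested β,β-disubstituted enone next to a neopentyl centre may be slow or divert to 1,2-addition. The fallback sets out from 8 and comes back at 9. Luche reduction (NaBH4, CeCl3·7H2O, MeOH, −78 °C) gives the pseudo-equatorial allylic alcohol F6, with the hydroxyl cis to the ring-fusion hydrogen. Hydroxyl-directed Simmons–Smith cyclopropanation (Et2Zn, CH2I2, CH2Cl2, 0 °C) puts the methylene on that same face, giving the cyclopropyl carbinol F7. Dess–Martin oxidation gives the cyclopropyl ketone F8. Li in NH3 cleaves the exocyclic cyclopropane bond that overlaps with the carbonyl, turning the methylene into the cis angular methyl and leaving the lithium enolate F9, which TMSCl/Et3N silylates to 9.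

Step 11. A β-branched primary alcohol and a di-ortho-substituted phenol are both poor Mitsunobu partners. The fallback sets out from 13 and comes back at 15. Tf2O and 2,6-lutidine in CH2Cl2 at −78 °C convert only the primary hydroxyl into the primary triflate F10, which 14 displaces by SN2 in the presence of Cs2CO3 in MeCN (−20 → 23 °C) to give 15.

## Further compounds

F1 | step 4 | 6'-methoxy-1',1'-dimethyl-3',4'-dihydro-1'H-spiro[1,3-dioxolane-2,2'-naphthalene] (ethylene ketal of 3) | COc1ccc2c(c1)CCC1(OCCO1)C2(C)C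
F2 | step 4 | 6'-methoxy-1',1'-dimethyl-3',4',5',8'-tetrahydro-1'H-spiro[1,3-dioxolane-2,2'-naphthalene] | COC1=CCC2=C(C1)CCC1(OCCO1)C2(C)C
F3 | step 4 | 6-ethylene ketal of 5,5-dimethyl-3,4,7,8-tetrahydronaphthalene-2,6(1H,5H)-dione (achiral β,γ-enone) | O=C1CCC2=C(C1)CCC1(OCCO1)C2(C)C
F4 | step 4 | 6-ethylene ketal of (4aS)-5,5-dimethyl-4,4a,7,8-tetrahydronaphthalene-2,6(3H,5H)-dione | O=C1CC[C@@H]2C(C)(C)C3(OCCO3)CCC2=C1
F5 | step 4 | (4aS)-5,5-dimethyl-4,4a,7,8-tetrahydronaphthalene-2,6(3H,5H)-dione | O=C1CC[C@@H]2C(C)(C)C(=O)CCC2=C1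
F6 | step 6 | (2S,4aS,6R)-5,5-dimethyl-6-[(triethylsilyl)oxy]-2,3,4,4a,5,6,7,8-octahydronaphthalen-2-ol | O[C@H]1CC[C@@H]2C(C)(C)[C@H](O[Si](CC)(CC)CC)CCC2=C1
F7 | step 6 | (2S,4aS,6R)-5,5-dimethyl-1,8a-methano-6-[(triethylsilyl)oxy]decahydronaphthalen-2-ol, methano bridge cis to the 2-hydroxyl and to H-4a | O[C@H]1CC[C@@H]2C(C)(C)[C@H](O[Si](CC)(CC)CC)CC[C@@]23C[C@@H]13
F8 | step 6 | (4aS,6R)-5,5-dimethyl-1,8a-methano-6-[(triethylsilyl)oxy]octahydronaphthalen-2(1H)-one, methano bridge cis to H-4a | O=C1CC[C@@H]2C(C)(C)[C@H](O[Si](CC)(CC)CC)CC[C@@]23C[C@@H]13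
F9 | step 6 | lithium (4aS,6R,8aS)-5,5,8a-trimethyl-6-[(triethylsilyl)oxy]-3,4,4a,5,6,7,8,8a-octahydronaphthalen-2-olate | [Li+].[O-]C=1CC[C@@H]2C(C)(C)[C@H](O[Si](CC)(CC)CC)CC[C@]2(C)C=1
F10 | step 11 | [(1S,4aS,6R,8aS)-6-hydroxy-5,5,8a-trimethyl-2-methylidenedecahydronaphthalen-1-yl]methyl trifluoromethanesulfonate | C=C1CC[C@@H]2C(C)(C)[C@H](O)CC[C@]2(C)[C@H]1COS(=O)(=O)C(F)(F)F
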